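**Strategy.** Everything rests on the Z-alkene C1'=C2', which lies between ring oxygen O1 on C6 of the dihydropyranone (allylic side) and the C4' hydroxyl (homoallylic side). Bridging these two oxygens with a diisopropylsilylene unit turns the alkene synthesis into closure of an eight-membered 1,3-dioxa-2-silacyclooctene, a ring too small for a trans double bond. One metathesis therefore creates C1'=C2' and fixes its cis geometry. The precursor is the mixed silaketal of the C4' homoallylic alcohol (C8' acetate and C6' silyl ether in place) and the C6 vinyl carbinol whose Z-enoate arm is the latent lactone; fluoride then releases the target in one operation.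

Key step: step 14

Remark on numbering and descriptors: locants follow the target (lactone C2–C6, side chain C1'–C10'). The target is 6S,4'R,6'R,8'R. In the silaketals 24–27 the descriptor of C6' reads S only because silicon on O4' reverses the CIP ranking of its two chain branches; its spatial arrangement never changes. C4' and C6 come from (R)- and (S)-epichlorohydrin; C8' and C6' are set by substrate control.

**Fragment A (C4' homoallylic alcohol 13)**

Step 1
Reactants: 1 (R)-epichlorohydrin
Product: 2 (2R)-1-chloropent-4-en-2-ol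
Conditions: CH2=CHMgBr (1.2 equiv), CuI (10 mol%), THF, −78 → −20 °C; aq NH4Cl
Reagents that add atoms: vinylmagnesium bromide, C=C[Mg]Br
Why: Copper-catalysed Grignard opening of a terminal epoxide (SN2 at the unsubstituted carbon) is reliable for epichlorohydrin at low temperature, and the C–O stereocentre (future C4') is not touched and stays R.

Step 2
Reactants: 2 (2R)-1-chloropent-4-en-2-ol
Product: 4 (2R)-1-(2-methyl-1,3-dithian-2-yl)pent-4-en-2-ol, via (R)-2-allyloxirane 3 (not isolated)
Conditions: 2-methyl-1,3-dithiane (2.3 equiv), n-BuLi (2.2 equiv), THF, −30 °C; then 2, DMPU, −78 °C → rt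
Reagents that add atoms: 2-methyl-1,3-dithiane, CC1SCCCS1
Why: Corey–Seebach umpolung alkylation: the first equivalent of lithiodithiane deprotonates 2, the chloroalkoxide closes to epoxide 3 (intramolecular Williamson reaction) and the second equivalent opens 3 at its terminal carbon, so the masked methyl ketone is attached without touching the stereocentre.

Step 3
Reactants: 4 (2R)-1-(2-methyl-1,3-dithian-2-yl)pent-4-en-2-ol
Product: 5 2-{(2R)-2-[(4-methoxybenzyl)oxy]pent-4-en-1-yl}-2-methyl-1,3-dithiane
Conditions: NaH (1.5 equiv), 4-methoxybenzyl chloride (1.3 equiv), Bu4NI (cat.), THF/DMF, 0 °C → rt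
Reagents that add atoms: 4-methoxybenzyl chloride, COc1ccc(CCl)cc1
Why: Williamson etherification; the PMB ether is chosen because a β-benzyloxy-type group delivers the 1,5-anti induction needed in step 5 and can later be removed oxidatively beside acetate, silyl ether and alkene.

Step 4
Reactants: 5 2-{(2R)-2-[(4-methoxybenzyl)oxy]pent-4-en-1-yl}-2-methyl-1,3-dithiane
Product: 6 (4R)-4-[(4-methoxybenzyl)oxy]hept-6-en-2-one
Conditions: MeI (10 equiv), CaCO3 (5 equiv), MeCN/H2O (9:1), 45 °C
Reagents that add atoms: water, O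
Why: Alkylative hydrolysis of the dithioacetal (S-methylation, then attack of water) under CaCO3 buffering should unmask the methyl ketone without β-elimination of the PMB ether.

Step 5
Reactants: 6 (4R)-4-[(4-methoxybenzyl)oxy]hept-6-en-2-one; 7 3-phenylpropanal
Product: 10 (3R,7R)-3-hydroxy-7-[(4-methoxybenzyl)oxy]-1-phenyldec-9-en-5-one, via boron enolate 8 (not isolated), via boron aldolate 9 (not isolated)
Conditions: Bu2BOTf (1.2 equiv), iPr2NEt (1.5 equiv), Et2O, −78 °C; 7 (1.3 equiv), −78 °C; pH 7 buffer, MeOH, 30% H2O2, 0 °C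
Reagents that add atoms: dibutylboron triflate, CCCCB(CCCC)OS(=O)(=O)C(F)(F)F (its boron unit stays only in the non-isolated 8 and 9)
Why: Boron-mediated aldol reaction of a β-alkoxy methyl ketone (kinetic enolisation on the methyl side): the β-PMB ether steers the aldehyde to one enolate face through the established 1,5-anti induction, so C8' should be set R relative to the R centre C4'.

Step 6
Reactants: 10 (3R,7R)-3-hydroxy-7-[(4-methoxybenzyl)oxy]-1-phenyldec-9-en-5-one
Product: 11 (3R,5R,7R)-5-hydroxy-7-[(4-methoxybenzyl)oxy]-1-phenyldec-9-en-3-yl acetate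
Conditions: SmI2 (0.3 equiv), CH3CHO (8 equiv), THF, −10 °C
Reagents that add atoms: acetaldehyde, CC=O
Why: Evans–Tishchenko reduction: the samarium-bound hemiacetal formed from the C8' hydroxyl and acetaldehyde delivers hydride intramolecularly to the C6' ketone through a chair-like six-membered transition state, which sets C6' anti to C8' (R) and leaves the acetate on O8', so the two oxygens are differentiated without protecting-group steps.

Step 7
Reactants: 11 (3R,5R,7R)-5-hydroxy-7-[(4-methoxybenzyl)oxy]-1-phenyldec-9-en-3-yl acetate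
Product: 12 (3R,5R,7R)-5-[(tert-butyldimethylsilyl)oxy]-7-[(4-methoxybenzyl)oxy]-1-phenyldec-9-en-3-yl acetate
Conditions: TBSOTf (1.3 equiv), 2,6-lutidine (2 equiv), CH2Cl2, −78 °C
Reagents that add atoms: tert-butyldimethylsilyl triflate, CC(C)(C)[Si](C)(C)OS(=O)(=O)C(F)(F)F
Why: Silylation of the free C6' hydroxyl with a silyl triflate and a hindered base at low temperature should be fast enough to forestall 1,3-acetyl migration.

Step 8
Reactants: 12 (3R,5R,7R)-5-[(tert-butyldimethylsilyl)oxy]-7-[(4-methoxybenzyl)oxy]-1-phenyldec-9-en-3-yl acetate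
Product: 13 (3R,5R,7R)-5-[(tert-butyldimethylsilyl)oxy]-7-hydroxy-1-phenyldec-9-en-3-yl acetate
Conditions: DDQ (1.3 equiv), CH2Cl2/pH 7 buffer (10:1), 0 °C
Reagents that add atoms: none
Why: Oxidative PMB cleavage by DDQ (benzylic hydride abstraction, then hydrolysis of the oxocarbenium ion) frees the C4' homoallylic hydroxyl while acetate, TBS ether and terminal alkene are inert.

**Fragment B (C6 vinyl carbinol 22)**

Step 9
Reactants: 14 (S)-epichlorohydrin
Product: 15 (2S)-1-chloro-5-(trimethylsilyl)pent-4-yn-2-ol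
Conditions: ethynyltrimethylsilane (1.3 equiv), n-BuLi (1.25 equiv), THF, −78 °C; BF3·OEt2 (1.3 equiv); 14, −78 °C; aq NH4Cl
Reagents that add atoms: ethynyltrimethylsilane, C#C[Si](C)(C)C
Why: Yamaguchi–Hirao alkynylation: the BF3-activated epoxide is opened by the lithium acetylide at its terminal carbon at −78 °C, the chloride stays in place and the stereocentre (future C6) is untouched.

Step 10
Reactants: 15 (2S)-1-chloro-5-(trimethylsilyl)pent-4-yn-2-ol
Product: 18 (3S)-hex-1-en-5-yn-3-ol, via alkynyl epoxide 16 (not isolated), via C-silyl enynol 17 (not isolated)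
Conditions: Me3S+ I− (4 equiv), n-BuLi (3.8 equiv), THF, −20 °C; 15, −20 °C → rt; then MeOH, K2CO3 (0.3 equiv), rt; isolation by careful distillation
Reagents that add atoms: trimethylsulfonium iodide, C[S+](C)C.[I-]
Why: Excess dimethylsulfonium methylide closes the chlorohydrin to epoxide 16, opens it at the terminal carbon and the betaine eliminates dimethyl sulfide (Corey–Chaykovsky-type one-carbon homologation of an epoxide to an allylic alcohol), so the carbinol centre is retained, and methanolysis then removes the alkynyl silyl group.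

Step 11
Reactants: 18 (3S)-hex-1-en-5-yn-3-ol; 19 methyl chloroformate
Product: 22 methyl (5S)-5-hydroxyhept-6-en-2-ynoate, via silyl ether 20 (not isolated), via silyloxy ynoate 21 (not isolated)
Conditions: n-BuLi (1.0 equiv), THF, −78 °C; Me3SiCl (1.05 equiv), −78 → 0 °C; n-BuLi (1.05 equiv), −78 °C; transfer into 19 (1.2 equiv), −78 → −20 °C; 1 M HCl, THF, 0 °C
Reagents that add atoms: chlorotrimethylsilane, C[Si](C)(C)Cl (its atoms stay only in the non-isolated 20 and 21)
Why: Acylation of a lithium acetylide with a chloroformate after transient O-silylation, which keeps the alkoxide from forming a carbonate; acidic work-up returns the free alcohol, and the ynoate, unlike a Z-enoate, cannot lactonise.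

**Union, key step and end game**

Step 12
Reactants: 13 (3R,5R,7R)-5-[(tert-butyldimethylsilyl)oxy]-7-hydroxy-1-phenyldec-9-en-3-yl acetate; 23 dichlorodiisopropylsilane; 22 methyl (5S)-5-hydroxyhept-6-en-2-ynoate
Product: 25 methyl (5S)-5-{[{[(4R,6S,8R)-8-acetoxy-6-[(tert-butyldimethylsilyl)oxy]-10-phenyldec-1-en-4-yl]oxy}di(propan-2-yl)silyl]oxy}hept-6-en-2-ynoate, via chlorosilane 24 (not isolated)
Conditions: 23 (3 equiv), imidazole (2 equiv), CH2Cl2, 0 °C → rt; excess 23 removed under high vacuum; then 22 (1.3 equiv), imidazole (3 equiv), DMF, rt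
Reagents that add atoms: none
Why: Stepwise silylation: with excess dichlorosilane the hindered diisopropylsilicon accepts only one alkoxide to give chlorosilane 24, which after removal of the excess reagent silylates allylic alcohol 22 (the standard preparation of unsymmetrical bis-alkoxysilanes).

Step 13
Reactants: 25 (ynoate silaketal)
Product: 26 methyl (2Z,5S)-5-{[{[(4R,6S,8R)-8-acetoxy-6-[(tert-butyldimethylsilyl)oxy]-10-phenyldec-1-en-4-yl]oxy}di(propan-2-yl)silyl]oxy}hepta-2,6-dienoate
Conditions: H2 (1 atm), Pd/CaCO3 poisoned with Pb(OAc)2 (10 wt%), quinoline (0.5 equiv), EtOAc/1-octene (10:1), rt, stopped as soon as 25 is consumed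
Reagents that add atoms: none
Why: Lindlar semihydrogenation: syn delivery of hydrogen on the poisoned palladium surface gives the Z-enoate because the alkyne binds far more strongly than alkenes, quinoline and 1-octene as sacrificial alkene guard the vinyl and allyl groups, and the silyl-blocked C6 oxygen cannot lactonise.

Step 14
Reactants: 26 (Z-enoate silaketal)
Product: 27 methyl (2Z)-4-[(4S,8R)-8-{(2S,4R)-4-acetoxy-2-[(tert-butyldimethylsilyl)oxy]-6-phenylhexyl}-2,2-di(propan-2-yl)-4,7-dihydro-8H-1,3,2-dioxasilocin-4-yl]but-2-enoate (eight-membered Z-dioxasilacyclooctene)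
Conditions: second-generation Grubbs catalyst (H2IMes)(PCy3)Cl2Ru=CHPh (10 mol% in two portions), 1,4-benzoquinone (20 mol%), CH2Cl2 (2 mM), 40 °C, argon sparge; ethyl vinyl ether quench
Reagents that add atoms: none
Why: The ruthenium benzylidene exchanges onto the unhindered allyl terminus (C2'), the resulting alkylidene adds across the C6 vinyl group in a [2+2] cycloaddition, and cycloreversion of the ruthenacyclobutane releases ethene and forms C1'=C2'. This is temporary silicon-tethered ring-closing metathesis of a bis-alkoxysilane, a known way to make cis-alkenes flanked by oxygen functions. The ring closed is the eight-membered 1,3-dioxa-2-silacyclooct-5-ene (O–Si–O, C6, C1'=C2', C3', C4'), formed by ring-closing metathesis with the new double bond endocyclic, and the two isopropyl groups on silicon favour the folded conformer that cyclises. No stereocentre is created; the geometry of C1'=C2' is dictated by ring size, because an eight-membered ring cannot accommodate a trans double bond. The step needs site selectivity among three alkenes and suppression of oligomerisation: only the allyl/vinyl pair can close a ring of reasonable size (vinyl plus enoate would give a cyclobutene, allyl plus enoate a nine-membered ring with loss of methyl acrylate), the Z-enoate is 1,2-disubstituted and electron-poor and so a reluctant partner, and high dilution holds back cross-metathesis.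

Step 15
Reactants: 27 (Z-dioxasilacyclooctene)
Product: 29 (6S)-6-[(1Z,4R,6R,8R)-8-acetoxy-4,6-dihydroxy-10-phenyldec-1-en-1-yl]-5,6-dihydro-2H-pyran-2-one, via triol hydroxy ester 28 (not isolated)
Conditions: HF·pyridine (excess), pyridine, THF, 0 °C → rt; then PPTS (cat.), CH2Cl2, rt if lactonisation is incomplete
Reagents that add atoms: none
Why: Fluoride-mediated desilylation under acidic conditions (so the acetate should neither migrate nor hydrolyse) frees O4', O6' and the C6 hydroxyl, which then closes onto the cis-disposed methyl ester by acid-catalysed transesterification to the six-membered lactone.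

**Compound list**

1 | (R)-epichlorohydrin, (2R)-2-(chloromethyl)oxirane | ClC[C@H]1CO1 | starting material
2 | (2R)-1-chloropent-4-en-2-ol | ClC[C@H](O)CC=C | intermediate
3 | (R)-2-allyloxirane, (2R)-2-(prop-2-en-1-yl)oxirane | C=CC[C@@H]1CO1 | intermediate (not isolated)
4 | (2R)-1-(2-methyl-1,3-dithian-2-yl)pent-4-en-2-ol | CC1(C[C@H](O)CC=C)SCCCS1 | intermediate
5 | 2-{(2R)-2-[(4-methoxybenzyl)oxy]pent-4-en-1-yl}-2-methyl-1,3-dithiane | CC1(C[C@H](OCc2ccc(OC)cc2)CC=C)SCCCS1 | intermediate
6 | (4R)-4-[(4-methoxybenzyl)oxy]hept-6-en-2-one | CC(=O)C[C@H](OCc1ccc(OC)cc1)CC=C | intermediate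
7 | 3-phenylpropanal | O=CCCc1ccccc1 | starting material
8 | dibutylboron enolate of 6, dibutyl{[(4R)-4-[(4-methoxybenzyl)oxy]hepta-1,6-dien-2-yl]oxy}borane | C=C(OB(CCCC)CCCC)C[C@H](OCc1ccc(OC)cc1)CC=C | intermediate (not isolated)
9 | dibutylboron aldolate, O3-dibutylboryl derivative of 10 (3R,7R) | CCCCB(CCCC)O[C@H](CCc1ccccc1)CC(=O)C[C@H](OCc1ccc(OC)cc1)CC=C | intermediate (not isolated)
10 | (3R,7R)-3-hydroxy-7-[(4-methoxybenzyl)oxy]-1-phenyldec-9-en-5-one | O[C@H](CCc1ccccc1)CC(=O)C[C@H](OCc1ccc(OC)cc1)CC=C | intermediate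
11 | (3R,5R,7R)-5-hydroxy-7-[(4-methoxybenzyl)oxy]-1-phenyldec-9-en-3-yl acetate | CC(=O)O[C@H](CCc1ccccc1)C[C@H](O)C[C@H](OCc1ccc(OC)cc1)CC=C | intermediate
12 | (3R,5R,7R)-5-[(tert-butyldimethylsilyl)oxy]-7-[(4-methoxybenzyl)oxy]-1-phenyldec-9-en-3-yl acetate | CC(=O)O[C@H](CCc1ccccc1)C[C@H](O[Si](C)(C)C(C)(C)C)C[C@H](OCc1ccc(OC)cc1)CC=C | intermediate
13 | (3R,5R,7R)-5-[(tert-butyldimethylsilyl)oxy]-7-hydroxy-1-phenyldec-9-en-3-yl acetate | CC(=O)O[C@H](CCc1ccccc1)C[C@H](O[Si](C)(C)C(C)(C)C)C[C@H](O)CC=C | intermediate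
14 | (S)-epichlorohydrin, (2S)-2-(chloromethyl)oxirane | ClC[C@@H]1CO1 | starting material
15 | (2S)-1-chloro-5-(trimethylsilyl)pent-4-yn-2-ol | ClC[C@@H](O)CC#C[Si](C)(C)C | intermediate
16 | trimethyl{3-[(2S)-oxiran-2-yl]prop-1-yn-1-yl}silane | C[Si](C)(C)C#CC[C@H]1CO1 | intermediate (not isolated)
17 | (3S)-6-(trimethylsilyl)hex-1-en-5-yn-3-ol | C=C[C@@H](O)CC#C[Si](C)(C)C | intermediate (not isolated)
18 | (3S)-hex-1-en-5-yn-3-ol | C=C[C@@H](O)CC#C | intermediate
19 | methyl chloroformate | COC(=O)Cl | starting material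
20 | trimethyl{[(3S)-hex-1-en-5-yn-3-yl]oxy}silane | C=C[C@@H](O[Si](C)(C)C)CC#C | intermediate (not isolated)
21 | methyl (5S)-5-[(trimethylsilyl)oxy]hept-6-en-2-ynoate | C=C[C@@H](O[Si](C)(C)C)CC#CC(=O)OC | intermediate (not isolated)
22 | methyl (5S)-5-hydroxyhept-6-en-2-ynoate | C=C[C@@H](O)CC#CC(=O)OC | intermediate
23 | dichlorodiisopropylsilane, dichlorodi(propan-2-yl)silane | CC(C)[Si](Cl)(Cl)C(C)C | starting material
24 | (3R,5S,7R)-5-[(tert-butyldimethylsilyl)oxy]-7-{[chlorodi(propan-2-yl)silyl]oxy}-1-phenyldec-9-en-3-yl acetate | CC(=O)O[C@H](CCc1ccccc1)C[C@H](O[Si](C)(C)C(C)(C)C)C[C@H](O[Si](Cl)(C(C)C)C(C)C)CC=C | intermediate (not isolated)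
25 | methyl (5S)-5-{[{[(4R,6S,8R)-8-acetoxy-6-[(tert-butyldimethylsilyl)oxy]-10-phenyldec-1-en-4-yl]oxy}di(propan-2-yl)silyl]oxy}hept-6-en-2-ynoate | CC(=O)O[C@H](CCc1ccccc1)C[C@H](O[Si](C)(C)C(C)(C)C)C[C@H](O[Si](C(C)C)(C(C)C)O[C@H](C=C)CC#CC(=O)OC)CC=C | intermediate
26 | methyl (2Z,5S)-5-{[{[(4R,6S,8R)-8-acetoxy-6-[(tert-butyldimethylsilyl)oxy]-10-phenyldec-1-en-4-yl]oxy}di(propan-2-yl)silyl]oxy}hepta-2,6-dienoate | CC(=O)O[C@H](CCc1ccccc1)C[C@H](O[Si](C)(C)C(C)(C)C)C[C@H](O[Si](C(C)C)(C(C)C)O[C@H](C=C)C/C=C\C(=O)OC)CC=C | intermediate (key-step precursor)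
27 | methyl (2Z)-4-[(4S,8R)-8-{(2S,4R)-4-acetoxy-2-[(tert-butyldimethylsilyl)oxy]-6-phenylhexyl}-2,2-di(propan-2-yl)-4,7-dihydro-8H-1,3,2-dioxasilocin-4-yl]but-2-enoate | CC(=O)O[C@H](CCc1ccccc1)C[C@H](O[Si](C)(C)C(C)(C)C)C[C@H]2C/C=C\[C@H](C/C=C\C(=O)OC)O[Si](C(C)C)(C(C)C)O2 | intermediate (key-step product)
28 | methyl (2Z,5S,6Z,9R,11R,13R)-13-acetoxy-5,9,11-trihydroxy-15-phenylpentadeca-2,6-dienoate | CC(=O)O[C@H](CCc1ccccc1)C[C@H](O)C[C@H](O)C/C=C\[C@@H](O)C/C=C\C(=O)OC | intermediate (not isolated)
29 | (6S)-6-[(1Z,4R,6R,8R)-8-acetoxy-4,6-dihydroxy-10-phenyldec-1-en-1-yl]-5,6-dihydro-2H-pyran-2-one | CC(=O)O[C@H](CCc1ccccc1)C[C@H](O)C[C@H](O)C/C=C\[C@@H]1CC=CC(=O)O1 | target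

**Step count.** Total: 15 steps. Longest linear sequence: 12 steps (steps 1–8, then 12–15); fragment B takes 3 steps (9–11).

**Steps most likely to fail**

1. Step 14 (ring-closing metathesis). The eight-membered closure may lag behind intermolecular metathesis at the allyl terminus (oligomerisation), and ruthenium hydrides formed on prolonged heating may isomerise the Z-enoate. Fallback by a salt-free Z-selective Wittig olefination, setting out from 12 and 22 and returning at 28. Ozonolysis of 12 with NaBH4 work-up should give primary alcohol F1; I2/PPh3/imidazole then gives iodide F2, and PPh3 in hot MeCN gives phosphonium iodide F3. In parallel 22 is silylated (TBSCl, imidazole) to TBS ether F4 and its vinyl group is ozonised (PPh3 work-up) to ynoate aldehyde F5. The ylide from F3 (NaN(SiMe3)2, THF, −78 °C) and F5 should give Z-alkene ynoate F6. Semihydrogenation over Pd/CaCO3 poisoned with Pb(OAc)2, now with no terminal alkene present, gives Z,Z-diene ester F7. DDQ removes the PMB group to give alcohol F8, and HF·pyridine leads to 28 and on to 29 as in step 15.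

2. Step 13 (semihydrogenation). Hydrogen uptake may not stop cleanly at the enoate, so the vinyl or allyl group is partly saturated, or the Z-enoate isomerises on the catalyst. Fallback by reversing the order, setting out from 25 and returning at 27. The metathesis of step 14 is run on 25 (the electron-poor internal ynoate is a poor enyne partner and cannot close a small ring) to give ynoate dioxasilacyclooctene F9. F9 has no terminal alkene left, and Lindlar reduction then gives 27.

3. Step 12 (mixed silaketal). Double substitution at silicon may give symmetrical bis-alkoxysilanes, or the second silylation at the hindered chlorosilane may stall. Fallback through a hydrosilyl ether, setting out from 13 and returning at 25. Chlorodiisopropylsilane and imidazole convert 13 into hydrosilyl ether F10, which can be purified. N-Bromosuccinimide (CH2Cl2, 0 °C) turns its Si–H bond into the Si–Br bond of bromosilane F11, and addition of 22 and imidazole to the same flask gives 25.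

**Further compounds**

F1 | step 14 | primary alcohol, 9-hydroxy analogue of 12 after loss of the terminal carbon | CC(=O)O[C@H](CCc1ccccc1)C[C@H](O[Si](C)(C)C(C)(C)C)C[C@H](OCc1ccc(OC)cc1)CCO
F2 | step 14 | iodide from F1 | CC(=O)O[C@H](CCc1ccccc1)C[C@H](O[Si](C)(C)C(C)(C)C)C[C@H](OCc1ccc(OC)cc1)CCI
F3 | step 14 | phosphonium iodide from F2 | CC(=O)O[C@H](CCc1ccccc1)C[C@H](O[Si](C)(C)C(C)(C)C)C[C@H](OCc1ccc(OC)cc1)CC[P+](c1ccccc1)(c1ccccc1)c1ccccc1.[I-]
F4 | step 14 | TBS ether of 22, methyl (5S)-5-[(tert-butyldimethylsilyl)oxy]hept-6-en-2-ynoate | C=C[C@@H](O[Si](C)(C)C(C)(C)C)CC#CC(=O)OC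
F5 | step 14 | ynoate aldehyde, methyl (5S)-5-[(tert-butyldimethylsilyl)oxy]-6-oxohex-2-ynoate | O=C[C@@H](O[Si](C)(C)C(C)(C)C)CC#CC(=O)OC
F6 | step 14 | Z-alkene ynoate (Wittig product) | CC(=O)O[C@H](CCc1ccccc1)C[C@H](O[Si](C)(C)C(C)(C)C)C[C@H](OCc1ccc(OC)cc1)C/C=C\[C@@H](O[Si](C)(C)C(C)(C)C)CC#CC(=O)OC
F7 | step 14 | Z,Z-diene ester | CC(=O)O[C@H](CCc1ccccc1)C[C@H](O[Si](C)(C)C(C)(C)C)C[C@H](OCc1ccc(OC)cc1)C/C=C\[C@@H](O[Si](C)(C)C(C)(C)C)C/C=C\C(=O)OC
F8 | step 14 | alcohol from F7 (free C4' hydroxyl) | CC(=O)O[C@H](CCc1ccccc1)C[C@H](O[Si](C)(C)C(C)(C)C)C[C@H](O)C/C=C\[C@@H](O[Si](C)(C)C(C)(C)C)C/C=C\C(=O)OC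
F9 | step 13 | ynoate dioxasilacyclooctene | CC(=O)O[C@H](CCc1ccccc1)C[C@H](O[Si](C)(C)C(C)(C)C)C[C@H]1C/C=C\[C@H](CC#CC(=O)OC)O[Si](C(C)C)(C(C)C)O1
F10 | step 12 | hydrosilyl ether of 13 | CC(=O)O[C@H](CCc1ccccc1)C[C@H](O[Si](C)(C)C(C)(C)C)C[C@H](O[SiH](C(C)C)C(C)C)CC=C
F11 | step 12 | bromosilane from F10 | CC(=O)O[C@H](CCc1ccccc1)C[C@H](O[Si](C)(C)C(C)(C)C)C[C@H](O[Si](Br)(C(C)C)C(C)C)CC=C
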